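**Retrosynthetic overview**
- Feature: in pyranone ring B (O1–C2–C3–C4–C4a–C8a) the C4 carbonyl sits between aromatic C4a of ring A and the C3–C2 unit, and C2, the only stereocentre, is β to that carbonyl.
- Target ⇐ (2R)-5,8-dimethoxychromanone (two O–CH3 cleavages) ⇐ flat 5,8-dimethoxychromone (C2–H set by asymmetric copper hydride 1,4-reduction).
- Chromone ring B ⇐ 2-iodo-3,6-dimethoxyphenol + carbon monoxide + (14Z)-nonadec-14-en-1-yne, forming C4a–C4, C4–C3 and O1–C2 in one operation.
- Iodophenol ⇐ 2,5-dimethoxyphenol (MOM ether, ortho-lithiation, iodine, unmasking); alkyne ⇐ (Z)-octadec-13-enal (Ohira–Bestmann homologation).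
- Ring order: ring A is purchased; ring B is the only ring formed, in the carbonylative annulation.

Key step: step 5

Assumption: 2,5-dimethoxyphenol and the pheromone component (Z)-octadec-13-enal are taken as purchasable, and the (S)-antipode of DTBM-SEGPHOS is taken to deliver hydride to the face of C2 that gives the 2R product; if a trial reduction shows the opposite sense, the (R)-ligand is used with no other change.

**Step 1**
Reactants: 1 2,5-dimethoxyphenol
Product: 2 1,4-dimethoxy-2-(methoxymethoxy)benzene
Conditions: NaH, MOMCl, THF, 0 °C → rt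
Reagents that add atoms: chloromethyl methyl ether, COCCl
Why: Williamson-type O-alkylation of the sodium phenoxide gives the MOM acetal, chosen because OMOM is a strong ortho-directing group for the lithiation and is removed by mild acid.

**Step 2**
Reactants: 2 1,4-dimethoxy-2-(methoxymethoxy)benzene
Product: 4 2-iodo-1,4-dimethoxy-3-(methoxymethoxy)benzene, via aryllithium 3 (not isolated)
Conditions: n-BuLi, TMEDA, THF, 0 °C; then I2, THF, −78 °C → rt
Reagents that add atoms: iodine, II
Why: Directed ortho-metalation: the ring proton between OMOM and OMe is the only one flanked by two coordinating oxygens, so n-BuLi should remove it selectively, and iodine quench of aryllithium 3 places iodine on the carbon that becomes C4a.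

**Step 3**
Reactants: 4 2-iodo-1,4-dimethoxy-3-(methoxymethoxy)benzene
Product: 5 2-iodo-3,6-dimethoxyphenol
Conditions: HCl (1.25 M in MeOH), 40 °C
Reagents that add atoms: none
Why: Acid-catalysed transacetalisation of the MOM acetal to methanol frees the phenol that becomes O1, while the aryl iodide and the methyl ethers are inert to dilute HCl at this temperature.

**Step 4**
Reactants: 6 (Z)-octadec-13-enal
Product: 8 (14Z)-nonadec-14-en-1-yne, via diazoalkene 7 (not isolated)
Conditions: dimethyl (1-diazo-2-oxopropyl)phosphonate, K2CO3, MeOH, 0 °C → rt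
Reagents that add atoms: dimethyl (1-diazo-2-oxopropyl)phosphonate, CC(=O)C(=[N+]=[N-])P(=O)(OC)OC
Why: Ohira–Bestmann (Seyferth–Gilbert) homologation: methanolysis of the reagent gives the diazomethylphosphonate anion, whose addition–elimination with the aldehyde gives diazoalkene 7, which loses N2 and rearranges by 1,2-hydrogen shift to the terminal alkyne under conditions mild enough to leave the Z-alkene untouched.

**Step 5**
Reactants: 5 2-iodo-3,6-dimethoxyphenol; 8 (14Z)-nonadec-14-en-1-yne; 9 carbon monoxide
Product: 12 2-[(12Z)-heptadec-12-en-1-yl]-5,8-dimethoxy-4H-chromen-4-one, via aryl ynone 10 (not isolated), via enaminone 11 (not isolated)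
Conditions: PdCl2(PPh3)2 (5 mol%), CO (20 atm), Et2NH, 120 °C, autoclave
Reagents that add atoms: none
Why: PdCl2(PPh3)2 is reduced in the amine to zerovalent palladium, which inserts into the C–I bond of 5; CO insertion gives an aroyl complex of divalent palladium, and coupling with the terminal carbon of 8 (deprotonated by Et2NH) releases ynone 10, forming C4a–C4 and C4–C3. Diethylamine then adds to the β-carbon of the ynone to give enaminone 11, and the ortho phenol oxygen attacks the same carbon and expels the amine, forming O1–C2. The closest known reaction type is the palladium-catalysed carbonylative coupling of 2-iodophenols with terminal alkynes in a secondary amine giving 2-substituted chromones, that is, a carbonylative Sonogashira coupling followed by amine-mediated cyclisation. Ring B closes in a 6-endo mode (6-endo-dig with respect to the ynone, addition–elimination on the enaminone), and the amine enforces this over 5-exo aurone closure because it makes the β-carbon the only electrophilic site. No stereocentre is formed; the step needs carbonylative over direct coupling, secured by CO pressure and the absence of a copper co-catalyst, and it needs the remote Z-alkene to stay out of Heck chemistry, which holds because an unactivated internal 1,2-dialkyl alkene reacts far more slowly with aryl- and acyl-palladium than CO and the alkyne do.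

**Step 6**
Reactants: 12 2-[(12Z)-heptadec-12-en-1-yl]-5,8-dimethoxy-4H-chromen-4-one
Product: 13 (2R)-2-[(12Z)-heptadec-12-en-1-yl]-5,8-dimethoxy-2,3-dihydro-4H-chromen-4-one
Conditions: Cu(OAc)2 (5 mol%), (S)-DTBM-SEGPHOS (5.5 mol%), (EtO)2MeSiH, t-BuOH, toluene, 0 °C → rt; then aq. NH4Cl
Reagents that add atoms: none
Why: Ligated monovalent copper hydride, formed from Cu(OAc)2 and the silane, adds hydride to C2 in a catalytic asymmetric 1,4-reduction of the kind known for 2-substituted chromones, the chiral bisphosphine on copper choosing the face so that C2 is set as R, after which t-BuOH protonates the copper enolate at C3 and the unactivated Z-alkene is not hydrocuprated at this temperature.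

**Step 7**
Reactants: 13 (2R)-2-[(12Z)-heptadec-12-en-1-yl]-5,8-dimethoxy-2,3-dihydro-4H-chromen-4-one
Product: 14 (2R)-2-[(12Z)-heptadec-12-en-1-yl]-5,8-dihydroxy-2,3-dihydro-4H-chromen-4-one
Conditions: BBr3 (5 equiv), CH2Cl2, −78 → 0 °C; MeOH, then aq. NaHCO3/Na2S2O4, under Ar
Reagents that add atoms: none
Why: Lewis-acid ether cleavage: BBr3 coordinates each methoxy oxygen (the 5-OMe helped by chelation to the C4 carbonyl) and bromide removes the methyl group by SN2, hydrolysis of the aryl borates frees both phenols, and the low temperature, the absence of base and the reductive work-up should protect C2, the Z-alkene and the air-sensitive hydroquinone.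

**Compound list**
1 | 2,5-dimethoxyphenol | COc1ccc(OC)c(O)c1 | starting material
2 | 1,4-dimethoxy-2-(methoxymethoxy)benzene | COCOc1cc(OC)ccc1OC | intermediate
3 | [3,6-dimethoxy-2-(methoxymethoxy)phenyl]lithium | COCOc1c([Li])c(OC)ccc1OC | intermediate
4 | 2-iodo-1,4-dimethoxy-3-(methoxymethoxy)benzene | COCOc1c(I)c(OC)ccc1OC | intermediate
5 | 2-iodo-3,6-dimethoxyphenol | COc1ccc(OC)c(I)c1O | intermediate
6 | (Z)-octadec-13-enal | CCCC/C=C\CCCCCCCCCCCC=O | starting material
7 | (14Z)-1-diazononadeca-1,14-diene | CCCC/C=C\CCCCCCCCCCCC=C=[N+]=[N-] | intermediate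
8 | (14Z)-nonadec-14-en-1-yne | CCCC/C=C\CCCCCCCCCCCC#C | intermediate
9 | carbon monoxide | [C-]#[O+] | starting material
10 | (15Z)-1-(2-hydroxy-3,6-dimethoxyphenyl)icos-15-en-2-yn-1-one | CCCC/C=C\CCCCCCCCCCCC#CC(=O)c1c(OC)ccc(OC)c1O | intermediate
11 | (2E,15Z)-3-(diethylamino)-1-(2-hydroxy-3,6-dimethoxyphenyl)icosa-2,15-dien-1-one | CCCC/C=C\CCCCCCCCCCC/C(N(CC)CC)=C\C(=O)c1c(OC)ccc(OC)c1O | intermediate
12 | 2-[(12Z)-heptadec-12-en-1-yl]-5,8-dimethoxy-4H-chromen-4-one | CCCC/C=C\CCCCCCCCCCCc1cc(=O)c2c(OC)ccc(OC)c2o1 | intermediate
13 | (2R)-2-[(12Z)-heptadec-12-en-1-yl]-5,8-dimethoxy-2,3-dihydro-4H-chromen-4-one | CCCC/C=C\CCCCCCCCCCC[C@@H]1CC(=O)c2c(OC)ccc(OC)c2O1 | intermediate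
14 | (2R)-2-[(12Z)-heptadec-12-en-1-yl]-5,8-dihydroxy-2,3-dihydro-4H-chromen-4-one | CCCC/C=C\CCCCCCCCCCC[C@@H]1CC(=O)c2c(O)ccc(O)c2O1 | target

**Step count**
Total steps: 7. Longest linear sequence: 6 (steps 1, 2, 3, 5, 6, 7); step 4 is a one-step branch that joins at step 5.

**Steps most likely to fail**

Step 5. The aryl iodide is flanked by a hydroxyl and a methoxy group, so oxidative addition and CO insertion may be slow. Diethylamine could then trap the aroyl–palladium as an amide, coupling without CO could lead to a benzofuran, or five-membered aurone closure could compete. The fallback sets out from aryllithium 3 (generated from 2 as in step 2) and from alkyne 8, and comes back to the route at chromone 12. Alkyne 8 is deprotonated with n-BuLi in THF at −78 °C and formylated with DMF to give (15Z)-icos-15-en-2-ynal F1. Aryllithium 3 adds to the aldehyde of F1 at −78 °C to give (15Z)-1-[3,6-dimethoxy-2-(methoxymethoxy)phenyl]icos-15-en-2-yn-1-ol F2, and MnO2 in CH2Cl2 oxidises this propargylic, benzylic alcohol to (15Z)-1-[3,6-dimethoxy-2-(methoxymethoxy)phenyl]icos-15-en-2-yn-1-one F3. HCl in MeOH removes the MOM group to give ynone 10, and Et2NH in EtOH at room temperature takes 10 through enaminone 11 to chromone 12.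

Step 6. Facial discrimination may be poor at this electron-rich, peri-substituted vinylogous ester, the C4 carbonyl may be over-reduced, or the C2 configuration may erode by ring opening of the enolate (retro-oxa-Michael) and reclosure. The fallback sets out from chromone 12 and comes back at chromanone 13. LiBH(s-Bu)3 in THF at −78 °C adds hydride 1,4 to give racemic 2-[(12Z)-heptadec-12-en-1-yl]-5,8-dimethoxy-2,3-dihydro-4H-chromen-4-one F4. Preparative HPLC on a chiral stationary phase separates 13 from (2S)-2-[(12Z)-heptadec-12-en-1-yl]-5,8-dimethoxy-2,3-dihydro-4H-chromen-4-one F5. The unwanted F5 can in principle be returned to F4 with DBU through reversible ring opening and resubmitted to the separation.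

Step 7. HBr set free in the quench may add to or isomerise the Z-alkene, acid-promoted ring opening may scramble C2, the 8-methyl ether may be cleaved incompletely, and the hydroquinone may oxidise in air. The fallback sets out from chromanone 13 and comes back at target 14. Oxidative demethylation with (NH4)2Ce(NO3)6 in MeCN/H2O at 0 °C gives (2R)-2-[(12Z)-heptadec-12-en-1-yl]-2,3-dihydro-4H-chromene-4,5,8-trione F6 without any Lewis or Brønsted acid strong enough to touch the alkene. Immediate reduction of the quinone with aqueous Na2S2O4 in EtOAc under argon gives 14.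

**Further compounds**
F1 | step 5 | (15Z)-icos-15-en-2-ynal | CCCC/C=C\CCCCCCCCCCCC#CC=O
F2 | step 5 | (15Z)-1-[3,6-dimethoxy-2-(methoxymethoxy)phenyl]icos-15-en-2-yn-1-ol | CCCC/C=C\CCCCCCCCCCCC#CC(O)c1c(OC)ccc(OC)c1OCOC
F3 | step 5 | (15Z)-1-[3,6-dimethoxy-2-(methoxymethoxy)phenyl]icos-15-en-2-yn-1-one | CCCC/C=C\CCCCCCCCCCCC#CC(=O)c1c(OC)ccc(OC)c1OCOC
F4 | step 6 | racemic 2-[(12Z)-heptadec-12-en-1-yl]-5,8-dimethoxy-2,3-dihydro-4H-chromen-4-one | CCCC/C=C\CCCCCCCCCCCC1CC(=O)c2c(OC)ccc(OC)c2O1
F5 | step 6 | (2S)-2-[(12Z)-heptadec-12-en-1-yl]-5,8-dimethoxy-2,3-dihydro-4H-chromen-4-one | CCCC/C=C\CCCCCCCCCCC[C@H]1CC(=O)c2c(OC)ccc(OC)c2O1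
F6 | step 7 | (2R)-2-[(12Z)-heptadec-12-en-1-yl]-2,3-dihydro-4H-chromene-4,5,8-trione | CCCC/C=C\CCCCCCCCCCC[C@@H]1CC(=O)C2=C(O1)C(=O)C=CC2=O
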